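**Plan**
- Retrosynthesis: the enol ester C–O bond, the C2 hydroxymethyl oxidation level and the C7 acetonyl group (placed with the help of a sacrificial C7 carboxyl) are adjusted last; the ring is then cut at C2=C3 and C6–C7 into aldehyde–enal 10 and ketodiester 12, and 10 is traced by α-ketol cleavage to cyclohexanone 4.
- Enabling feature: C7–C1–C2 and the hydroxymethyl carbon of the seven-membered ring map onto a 3-oxopentanedioate, while C3 and C6 are the two electrophilic ends (aldehyde carbon and enal β-carbon) of the C3–C4–C5–C6 chain.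
- Forward: conjugate addition builds C5 on a cyclohexanone, the six-membered ring is opened, the chain is closed onto the ketodiester to give the only ring of the target (step 8), and the three side arms are then finished.
- Stereochemistry: C5 comes from the ligand-controlled copper-catalysed conjugate addition (step 1), C6 from the amine catalyst in step 8 (arm cis to the C5 methyl), C7 from kinetic protonation in the palladium-catalysed decarboxylation (step 15), and the E enol ester from equilibrating acylation (step 14).

Key step: step 8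

Remark: ring locants are those of cyclohept-2-en-1-one (C1 C=O, C2 bearing CH2OH, C3 =CH, C4 CH2, C5 quaternary, C6 bearing the enol ester arm, C7 bearing the acetonyl group); the target is (5S,6S,7R).
Remark: the sense of induction in steps 1 and 8 is assigned from the accepted models for these catalyst classes; the catalyst enantiomer is the variable to exchange if an assignment had to be reversed.
Remark: diallyl ester 12 is assumed not to be a stock chemical and is made in step 7.
Remark: 14 is written in its open keto-aldehyde form; it is expected to equilibrate with its C1–C7 enol and the derived cyclic lactol.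

**Step 1**
Reactants: 1 5-bromo-2-methylpent-2-ene; 2 3-methylcyclohex-2-en-1-one
Product: 4 (3S)-3-methyl-3-(4-methylpent-3-en-1-yl)cyclohexan-1-one, via Grignard reagent 3 (not isolated)
Conditions: Mg turnings, Et2O, rt (gives 3); then 2, Cu(OTf)2 (3 mol %), chiral N-mesityl hydroxyalkyl imidazolinium salt (leucinol-derived carbene precursor, 4 mol %), Et2O, 0 °C; aq. NH4Cl
Reagents that add atoms: magnesium, [Mg] (retained in intermediate 3 only)
Why: Copper-catalysed asymmetric conjugate addition of the primary alkyl Grignard reagent to the β-methyl enone creates the all-carbon quaternary centre (future C5), the enantiomer of the carbene ligand being chosen so that the homoprenyl group reaches the enone face that gives the S ketone.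

**Step 2**
Reactants: 4 (3S)-3-methyl-3-(4-methylpent-3-en-1-yl)cyclohexan-1-one
Product: 6 (2RS,5R)-2-hydroxy-5-methyl-5-(4-methylpent-3-en-1-yl)cyclohexan-1-one, via potassium enolate 5 (not isolated)
Conditions: KN(SiMe3)2, THF, −78 °C (gives 5); then 2-(phenylsulfonyl)-3-phenyloxaziridine, −78 °C; aq. NH4Cl
Reagents that add atoms: 2-(phenylsulfonyl)-3-phenyloxaziridine, O=S(=O)(c1ccccc1)N1OC1c1ccccc1; potassium bis(trimethylsilyl)amide, C[Si](C)(C)[N-][Si](C)(C)C.[K+] (potassium retained in intermediate 5 only)
Why: Kinetic deprotonation takes the unhindered methylene remote from the quaternary carbon rather than the neopentyl one, and electrophilic enolate hydroxylation with the N-sulfonyloxaziridine (no peracid, so the trisubstituted alkene is spared) gives the α-ketol, whose new carbinol centre is of no consequence because it is destroyed in step 3.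

**Step 3**
Reactants: 6 (2RS,5R)-2-hydroxy-5-methyl-5-(4-methylpent-3-en-1-yl)cyclohexan-1-one
Product: 7 methyl (3R)-3,7-dimethyl-3-(3-oxopropyl)oct-6-enoate
Conditions: Pb(OAc)4, MeOH–benzene (1:2), 0 °C
Reagents that add atoms: methanol, CO
Why: Lead tetraacetate cleavage of the α-ketol in methanol (glycol-type cleavage of the hemiketal) opens the ring between carbonyl and carbinol carbons, so that the two-carbon arm ends as a methyl ester and the three-carbon arm as an aldehyde, already differentiated.

**Step 4**
Reactants: 7 methyl (3R)-3,7-dimethyl-3-(3-oxopropyl)oct-6-enoate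
Product: 8 methyl (3S)-3,7-dimethyl-3-[(1E)-3-oxoprop-1-en-1-yl]oct-6-enoate
Conditions: IBX (1.5 equiv), DMSO–fluorobenzene (1:2), 65 °C
Reagents that add atoms: none
Why: IBX-mediated α,β-dehydrogenation of the aldehyde should install the thermodynamically preferred E enal next to the quaternary carbon, while the ester arm has no β-hydrogen and cannot react (the descriptor change is formal).

**Step 5**
Reactants: 8 methyl (3S)-3,7-dimethyl-3-[(1E)-3-oxoprop-1-en-1-yl]oct-6-enoate
Product: 9 (2E,4S)-4-(2-hydroxyethyl)-4,8-dimethylnona-2,7-dien-1-ol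
Conditions: iBu2AlH (5 equiv), CH2Cl2, −78 → 0 °C; aq. potassium sodium tartrate
Reagents that add atoms: none
Why: Exhaustive hydride reduction converts the ester into the primary alcohol and the enal, by 1,2-addition, into the E allylic alcohol, which avoids the impossible partial reduction of an ester beside an enal.

**Step 6**
Reactants: 9 (2E,4S)-4-(2-hydroxyethyl)-4,8-dimethylnona-2,7-dien-1-ol
Product: 10 (2E,4S)-4,8-dimethyl-4-(2-oxoethyl)nona-2,7-dienal
Conditions: DMP (1,1,1-triacetoxy-1,1-dihydro-1,2-benziodoxol-3(1H)-one, 2.4 equiv), NaHCO3, CH2Cl2, 0 °C → rt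
Reagents that add atoms: none
Why: Double periodinane oxidation under buffered, non-enolising conditions should give the aldehyde–enal, which is protected against intramolecular aldol closure because the E alkene holds the two carbonyl arms apart and the enal has no γ-hydrogen.

**Step 7**
Reactants: 11 dimethyl 3-oxopentanedioate
Product: 12 diallyl 3-oxopentanedioate
Conditions: allyl alcohol (6 equiv), DMAP (10 mol %), toluene, reflux, 4 Å molecular sieves (removal of MeOH)
Reagents that add atoms: allyl alcohol, C=CCO
Why: DMAP-assisted thermal transesterification of the enolisable β-keto ester (through its acylketene) exchanges both methyl groups for allyl groups, which later allow neutral, hydride-free removal of the C7 carboxyl.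

**Step 8**
Reactants: 10 (2E,4S)-4,8-dimethyl-4-(2-oxoethyl)nona-2,7-dienal; 12 diallyl 3-oxopentanedioate
Product: 14 diallyl (5S,6S)-5-methyl-5-(4-methylpent-3-en-1-yl)-1-oxo-6-(2-oxoethyl)cyclohept-2-ene-2,7-dicarboxylate, via Knoevenagel adduct 13 (not isolated)
Conditions: ethylenediammonium diacetate (5 mol %), 4 Å molecular sieves, CH2Cl2 (0.02 M), 0 °C (gives 13); then (R)-2-{bis[3,5-bis(trifluoromethyl)phenyl](trimethylsilyloxy)methyl}pyrrolidine (20 mol %), PhCO2H (20 mol %), 0 °C → rt
Reagents that add atoms: none
Why: Proposed new method: the ammonium acetate condenses one active methylene of 12 with the unhindered saturated aldehyde of 10 (Knoevenagel condensation, forming C2=C3) to give 13, after which the prolinol silyl ether turns the enal into an E iminium ion and the remaining C7 methylene, as its enol, adds to C6 in an intramolecular Michael reaction; the closest known reactions are amine-catalysed Knoevenagel condensations of 3-oxoglutarates and iminium-catalysed Michael additions of β-keto esters to enals, which have not been joined in a seven-ring-forming (4+3) annulation. The cycloheptenone closes at C6–C7 in the 7-exo-trig mode, helped by the cis-disposed C2=C3 bond (reached through reversible amine addition to the alkylidene) and by the geminal substitution at C5. C6 is set by the catalyst, whose silyloxydiarylmethyl group blocks one face of the iminium ion; the R catalyst is chosen so that C7 arrives on the face that leaves the C6 arm cis to the C5 methyl (6S), the neighbouring quaternary centre alone offering little bias, and C7 stays epimerisable as an enolised β-keto ester until step 15. The step needs condensation before conjugate addition, because the reverse order would enter the known Michael–Knoevenagel route to a cyclohexenone; this order should be secured by the neopentyl shielding of the enal β-carbon against intermolecular attack and by starting with the achiral ammonium salt at 0 °C. It also needs the Michael closure to outrun an intramolecular oxa-Diels–Alder reaction of the alkylidene keto ester with the side-chain alkene, which normally requires heating, and transannular attack of the arm enamine on C3, which is disfavoured because the product rests as the C1–C7 enol or its lactol.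

**Step 9**
Reactants: 14 diallyl (5S,6S)-5-methyl-5-(4-methylpent-3-en-1-yl)-1-oxo-6-(2-oxoethyl)cyclohept-2-ene-2,7-dicarboxylate
Product: 15 diallyl (5S,6S)-6-(1,3-dioxolan-2-ylmethyl)-5-methyl-5-(4-methylpent-3-en-1-yl)-1-oxocyclohept-2-ene-2,7-dicarboxylate
Conditions: 1,2-bis(trimethylsilyloxy)ethane, TMSOTf (5 mol %), CH2Cl2, −78 → −20 °C; aq. NaHCO3
Reagents that add atoms: 1,2-bis(trimethylsilyloxy)ethane, C[Si](C)(C)OCCO[Si](C)(C)C
Why: Low-temperature silyl-triflate-catalysed acetalisation is selective for the aldehyde, since the ring ketone is held as the enol of a β-keto ester, and closure of the five-membered dioxolane should pull the lactol equilibrium to the open, protected form.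

**Step 10**
Reactants: 15 diallyl (5S,6S)-6-(1,3-dioxolan-2-ylmethyl)-5-methyl-5-(4-methylpent-3-en-1-yl)-1-oxocyclohept-2-ene-2,7-dicarboxylate
Product: 17 allyl (5S,6S)-6-(1,3-dioxolan-2-ylmethyl)-2-(hydroxymethyl)-5-methyl-5-(4-methylpent-3-en-1-yl)-1-oxocyclohept-2-ene-7-carboxylate, via sodium enolate 16 (not isolated)
Conditions: NaH (1.05 equiv), THF, 0 °C (gives 16); then iBu2AlH (2.5 equiv), −78 °C; aq. potassium sodium tartrate
Reagents that add atoms: sodium hydride, [Na+].[H-] (sodium retained in intermediate 16 only)
Why: Deprotonation converts the β-keto ester into its sodium enolate, which shields both the C1 carbonyl and the C7 ester from hydride (in situ enolate protection), so that the aluminium hydride should reduce only the conjugated C2 allyl ester, by 1,2-addition, to the allylic alcohol.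

**Step 11**
Reactants: 17 allyl (5S,6S)-6-(1,3-dioxolan-2-ylmethyl)-2-(hydroxymethyl)-5-methyl-5-(4-methylpent-3-en-1-yl)-1-oxocyclohept-2-ene-7-carboxylate
Product: 18 allyl (5S,6S)-2-[(tert-butyldiphenylsilyloxy)methyl]-6-(1,3-dioxolan-2-ylmethyl)-5-methyl-5-(4-methylpent-3-en-1-yl)-1-oxocyclohept-2-ene-7-carboxylate
Conditions: TBDPSCl, imidazole, CH2Cl2, 0 °C → rt
Reagents that add atoms: tert-butyl(chloro)diphenylsilane, CC(C)(C)[Si](Cl)(c1ccccc1)c1ccccc1
Why: Standard silylation of the primary allylic alcohol, the hydrogen-bonded enol of the β-keto ester being too hindered to react; the acid-robust silyl group is chosen to survive step 13.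

**Step 12**
Reactants: 18 allyl (5S,6S)-2-[(tert-butyldiphenylsilyloxy)methyl]-6-(1,3-dioxolan-2-ylmethyl)-5-methyl-5-(4-methylpent-3-en-1-yl)-1-oxocyclohept-2-ene-7-carboxylate
Product: 19 allyl (5S,6R,7ξ)-2-[(tert-butyldiphenylsilyloxy)methyl]-6-(1,3-dioxolan-2-ylmethyl)-5-methyl-5-(4-methylpent-3-en-1-yl)-1-oxo-7-(2-oxopropyl)cyclohept-2-ene-7-carboxylate (C5 and C6 unchanged in space; the 6R descriptor is formal)
Conditions: chloroacetone, K2CO3, NaI (20 mol %), acetone, rt → 40 °C
Reagents that add atoms: chloroacetone, CC(=O)CCl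
Why: C-alkylation of the soft potassium enolate of the β-keto ester with iodoacetone formed in situ (Finkelstein exchange) makes C7 quaternary and non-epimerisable; its configuration does not matter because it is erased in step 15.

**Step 13**
Reactants: 19 allyl (5S,6R,7ξ)-2-[(tert-butyldiphenylsilyloxy)methyl]-6-(1,3-dioxolan-2-ylmethyl)-5-methyl-5-(4-methylpent-3-en-1-yl)-1-oxo-7-(2-oxopropyl)cyclohept-2-ene-7-carboxylate
Product: 20 allyl (5S,6R,7ξ)-2-[(tert-butyldiphenylsilyloxy)methyl]-5-methyl-5-(4-methylpent-3-en-1-yl)-1-oxo-6-(2-oxoethyl)-7-(2-oxopropyl)cyclohept-2-ene-7-carboxylate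
Conditions: PPTS (0.3 equiv), acetone–H2O (10:1), 50 °C
Reagents that add atoms: water, O
Why: Mild acid-catalysed acetal hydrolysis frees the aldehyde while the silyl ether, the allyl ester and the enone should survive; the 1,4-diketone cannot aromatise to a furan because C7 carries no hydrogen.

**Step 14**
Reactants: 20 allyl (5S,6R,7ξ)-2-[(tert-butyldiphenylsilyloxy)methyl]-5-methyl-5-(4-methylpent-3-en-1-yl)-1-oxo-6-(2-oxoethyl)-7-(2-oxopropyl)cyclohept-2-ene-7-carboxylate
Product: 21 allyl (5S,6R,7ξ)-2-[(tert-butyldiphenylsilyloxy)methyl]-5-methyl-6-[(E)-2-(3-methylbut-2-enoyloxy)ethenyl]-5-(4-methylpent-3-en-1-yl)-1-oxo-7-(2-oxopropyl)cyclohept-2-ene-7-carboxylate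
Conditions: 3-methylbut-2-enoic anhydride (2 equiv), Et3N, DMAP (0.3 equiv), CH2Cl2, rt → 40 °C
Reagents that add atoms: 3-methylbut-2-enoic anhydride, CC(C)=CC(=O)OC(=O)C=C(C)C
Why: DMAP-mediated O-acylation of the aldehyde enol (enol esterification) under equilibrating conditions should favour the E enol ester, in which the acyloxy group avoids the bulky ring carbon; the anhydride avoids the vinylketene path that deconjugates senecioyl chlorides, the methyl ketone enolises far more slowly than the aldehyde, and any Z isomer would be removed by chromatography at this robust stage.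

**Step 15**
Reactants: 21 allyl (5S,6R,7ξ)-2-[(tert-butyldiphenylsilyloxy)methyl]-5-methyl-6-[(E)-2-(3-methylbut-2-enoyloxy)ethenyl]-5-(4-methylpent-3-en-1-yl)-1-oxo-7-(2-oxopropyl)cyclohept-2-ene-7-carboxylate
Product: 22 (5S,6S,7R)-2-[(tert-butyldiphenylsilyloxy)methyl]-5-methyl-6-[(E)-2-(3-methylbut-2-enoyloxy)ethenyl]-5-(4-methylpent-3-en-1-yl)-7-(2-oxopropyl)cyclohept-2-en-1-one
Conditions: Pd(OAc)2 (5 mol %), PPh3 (12 mol %), 2,2-dimethyl-1,3-dioxane-4,6-dione (2.5 equiv), 1,4-dioxane, rt
Reagents that add atoms: none
Why: Zerovalent palladium formed in situ ionises the allyl ester, the β-keto carboxylate loses CO2, and the C1–C7 enolate is protonated by the acidic dioxanedione, which also takes up the allyl group (decarboxylative protonation of an allyl β-keto ester); kinetic protonation from the face opposite the adjacent C6 arm should place hydrogen trans and the acetonyl group cis to that arm (7R) in a non-basic medium that does not epimerise the product.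

**Step 16**
Reactants: 22 (5S,6S,7R)-2-[(tert-butyldiphenylsilyloxy)methyl]-5-methyl-6-[(E)-2-(3-methylbut-2-enoyloxy)ethenyl]-5-(4-methylpent-3-en-1-yl)-7-(2-oxopropyl)cyclohept-2-en-1-one
Product: 23 (5S,6S,7R)-2-(hydroxymethyl)-5-methyl-6-[(E)-2-(3-methylbut-2-enoyloxy)ethenyl]-5-(4-methylpent-3-en-1-yl)-7-(2-oxopropyl)cyclohept-2-en-1-one (CNP0247522.1)
Conditions: HF·pyridine, THF–pyridine, 0 °C → rt
Reagents that add atoms: none
Why: Buffered fluoride desilylation frees the primary allylic alcohol under weakly acidic conditions that should leave the enol ester, the enone and the epimerisable C7 centre untouched.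

**Compound list**
1 | 5-bromo-2-methylpent-2-ene | CC(C)=CCCBr | starting material
2 | 3-methylcyclohex-2-en-1-one | CC1=CC(=O)CCC1 | starting material
3 | (4-methylpent-3-en-1-yl)magnesium bromide | CC(C)=CCC[Mg]Br | intermediate (not isolated)
4 | (3S)-3-methyl-3-(4-methylpent-3-en-1-yl)cyclohexan-1-one | O=C1CCC[C@@](C)(CCC=C(C)C)C1 | intermediate
5 | potassium (5R)-5-methyl-5-(4-methylpent-3-en-1-yl)cyclohex-1-en-1-olate | [K+].[O-]C1=CCC[C@@](C)(CCC=C(C)C)C1 | intermediate (not isolated)
6 | (2RS,5R)-2-hydroxy-5-methyl-5-(4-methylpent-3-en-1-yl)cyclohexan-1-one | O=C1C(O)CC[C@@](C)(CCC=C(C)C)C1 | intermediate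
7 | methyl (3R)-3,7-dimethyl-3-(3-oxopropyl)oct-6-enoate | O=CCC[C@@](C)(CCC=C(C)C)CC(=O)OC | intermediate
8 | methyl (3S)-3,7-dimethyl-3-[(1E)-3-oxoprop-1-en-1-yl]oct-6-enoate | O=C/C=C/[C@@](C)(CCC=C(C)C)CC(=O)OC | intermediate
9 | (2E,4S)-4-(2-hydroxyethyl)-4,8-dimethylnona-2,7-dien-1-ol | OC/C=C/[C@@](C)(CCC=C(C)C)CCO | intermediate
10 | (2E,4S)-4,8-dimethyl-4-(2-oxoethyl)nona-2,7-dienal | O=C/C=C/[C@@](C)(CCC=C(C)C)CC=O | intermediate
11 | dimethyl 3-oxopentanedioate | COC(=O)CC(=O)CC(=O)OC | starting material
12 | diallyl 3-oxopentanedioate | C=CCOC(=O)CC(=O)CC(=O)OCC=C | intermediate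
13 | diallyl 2-[(3S,4E)-3-methyl-3-(4-methylpent-3-en-1-yl)-6-oxohex-4-en-1-ylidene]-3-oxopentanedioate (alkylidene E/Z interconverting) | C=CCOC(=O)CC(=O)C(C(=O)OCC=C)=CC[C@](C)(CCC=C(C)C)/C=C/C=O | intermediate (not isolated)
14 | diallyl (5S,6S)-5-methyl-5-(4-methylpent-3-en-1-yl)-1-oxo-6-(2-oxoethyl)cyclohept-2-ene-2,7-dicarboxylate (C7 epimers, enolised) | C=CCOC(=O)C1C(=O)C(C(=O)OCC=C)=CC[C@](C)(CCC=C(C)C)[C@H]1CC=O | intermediate
15 | diallyl (5S,6S)-6-(1,3-dioxolan-2-ylmethyl)-5-methyl-5-(4-methylpent-3-en-1-yl)-1-oxocyclohept-2-ene-2,7-dicarboxylate | C=CCOC(=O)C1C(=O)C(C(=O)OCC=C)=CC[C@](C)(CCC=C(C)C)[C@H]1CC2OCCO2 | intermediate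
16 | sodium enolate of 15 (C1–O−, C1=C7) | [Na+].C=CCOC(=O)C1=C([O-])C(C(=O)OCC=C)=CC[C@](C)(CCC=C(C)C)[C@H]1CC2OCCO2 | intermediate (not isolated)
17 | allyl (5S,6S)-6-(1,3-dioxolan-2-ylmethyl)-2-(hydroxymethyl)-5-methyl-5-(4-methylpent-3-en-1-yl)-1-oxocyclohept-2-ene-7-carboxylate | C=CCOC(=O)C1C(=O)C(CO)=CC[C@](C)(CCC=C(C)C)[C@H]1CC2OCCO2 | intermediate
18 | allyl (5S,6S)-2-[(tert-butyldiphenylsilyloxy)methyl]-6-(1,3-dioxolan-2-ylmethyl)-5-methyl-5-(4-methylpent-3-en-1-yl)-1-oxocyclohept-2-ene-7-carboxylate | C=CCOC(=O)C1C(=O)C(CO[Si](c2ccccc2)(c2ccccc2)C(C)(C)C)=CC[C@](C)(CCC=C(C)C)[C@H]1CC2OCCO2 | intermediate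
19 | allyl (5S,6R,7ξ)-2-[(tert-butyldiphenylsilyloxy)methyl]-6-(1,3-dioxolan-2-ylmethyl)-5-methyl-5-(4-methylpent-3-en-1-yl)-1-oxo-7-(2-oxopropyl)cyclohept-2-ene-7-carboxylate | C=CCOC(=O)C1(CC(C)=O)C(=O)C(CO[Si](c2ccccc2)(c2ccccc2)C(C)(C)C)=CC[C@](C)(CCC=C(C)C)[C@H]1CC2OCCO2 | intermediate
20 | allyl (5S,6R,7ξ)-2-[(tert-butyldiphenylsilyloxy)methyl]-5-methyl-5-(4-methylpent-3-en-1-yl)-1-oxo-6-(2-oxoethyl)-7-(2-oxopropyl)cyclohept-2-ene-7-carboxylate | C=CCOC(=O)C1(CC(C)=O)C(=O)C(CO[Si](c2ccccc2)(c2ccccc2)C(C)(C)C)=CC[C@](C)(CCC=C(C)C)[C@H]1CC=O | intermediate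
21 | allyl (5S,6R,7ξ)-2-[(tert-butyldiphenylsilyloxy)methyl]-5-methyl-6-[(E)-2-(3-methylbut-2-enoyloxy)ethenyl]-5-(4-methylpent-3-en-1-yl)-1-oxo-7-(2-oxopropyl)cyclohept-2-ene-7-carboxylate | C=CCOC(=O)C1(CC(C)=O)C(=O)C(CO[Si](c2ccccc2)(c2ccccc2)C(C)(C)C)=CC[C@](C)(CCC=C(C)C)[C@H]1/C=C/OC(=O)C=C(C)C | intermediate
22 | (5S,6S,7R)-2-[(tert-butyldiphenylsilyloxy)methyl]-5-methyl-6-[(E)-2-(3-methylbut-2-enoyloxy)ethenyl]-5-(4-methylpent-3-en-1-yl)-7-(2-oxopropyl)cyclohept-2-en-1-one | CC(=O)C[C@H]1C(=O)C(CO[Si](c2ccccc2)(c2ccccc2)C(C)(C)C)=CC[C@](C)(CCC=C(C)C)[C@H]1/C=C/OC(=O)C=C(C)C | intermediate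
23 | (5S,6S,7R)-2-(hydroxymethyl)-5-methyl-6-[(E)-2-(3-methylbut-2-enoyloxy)ethenyl]-5-(4-methylpent-3-en-1-yl)-7-(2-oxopropyl)cyclohept-2-en-1-one | CC(=O)C[C@H]1C(=O)C(CO)=CC[C@](C)(CCC=C(C)C)[C@H]1/C=C/OC(=O)C=C(C)C | target

**Step count**
Total: 16 steps. Longest linear sequence: 15 steps (steps 1–6 and 8–16); step 7 is a one-step side branch.

**Steps most likely to fail**

Step 8 (proposed new method). Iminium formation at the enal, whose β-carbon is flanked by the quaternary centre, may be slow. Adduct 13 would then be consumed by intermolecular Michael oligomerisation or by an intramolecular oxa-Diels–Alder reaction with the trisubstituted alkene, or an amine-base background cyclisation would erode the C6 selectivity. The fallback uses known chemistry, sets out from 10 and 12 and returns at 14. The condensation is run alone with ethylenediammonium diacetate (CH2Cl2, 0 °C) and 13 is isolated. The ring is then closed by activating the nucleophile instead of the electrophile, through the chelated magnesium enolate of the β-keto ester (MgBr2·OEt2, Et3N, CH2Cl2, −20 °C, high dilution), an intramolecular Michael addition under substrate control that needs no iminium ion. The C6 epimers of 14 would be separated by chromatography, if necessary after conversion into 15. No compound outside the list is made.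

Step 10. Hydride delivery may not stay confined to the C2 ester: incomplete enolate formation would expose the C1 carbonyl and the C7 ester, or the alkylidene ester could be reduced in the conjugate sense.

Step 15. Protonation of the C1–C7 enol may occur on the face syn to the C6 arm, so that the C7 epimer predominates.

**Further compounds**
F0 | step 8 | none | none
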